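**Retrosynthetic overview**

1. The O–C(CH3)2 carbon of ring D (the 2,2-dimethyl-dihydropyran fused to quinolone unit 2) is unmasked at the end from a CH3/CH2CO2Me carbon in ester 12, by ester cleavage and reductive decarboxylation.
2. Key disconnection: ring D is cut at two bonds, C3 of quinolone unit 2 to the ring-fusion CH, and the O–CH carbon to the quaternary O–C carbon. This gives glycal 8 (ring C, the dihydropyran on quinolone unit 1, already in place) and iodo-quinolone 11. In the forward sense a radical addition/cyclisation annulation joins them, and ring D closes last by the bond between the O–CH carbon and the quaternary O–C carbon.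
3. Enabling feature: that bond links two oxygen-bearing carbons. One is the O–CH carbon shared by rings C and D (on the C4–O of unit 1); the other is the O–C(CH3)2 carbon on the C4–O of unit 2. The first can therefore be the α-oxy radical of ring C, born when an aryl radical adds to the enol ether C=C of ring C; the second can be the β-carbon of a β-aryloxycrotonate.
4. Glycal 8 comes from quinolinol 4 and dienal 3 by enantioselective iminium Michael addition/hemiacetalisation, then dehydration. This sets the isobutenyl-bearing CH, which later controls both ring-fusion centres. Dienal 3 comes from prenal by Wittig homologation.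
5. Iodide 11 comes from 4 by C3-iodination and O-addition to methyl but-2-ynoate. Ring order: ring C (step 2), then ring D (step 6).

Key step: step 6

Assumption: the (S)-catalyst follows the usual iminium face model with dienal 3 (otherwise its enantiomer is used); the lactol carbon of 6 and 7 and the new quaternary carbon of 12, 13 and 14 are epimer mixtures that converge later and are left open in the SMILES.

**Route**

Step 1
Reactants: 1 3-methylbut-2-enal (prenal); 2 (triphenylphosphoranylidene)acetaldehyde
Product: 3 (2E)-5-methylhexa-2,4-dienal
Conditions: 1 (1.5 equiv), PhMe, 80 °C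
Reagents that add atoms: none
Why: Wittig olefination with the stabilised formylmethylene ylide should give the (E)-dienal, and the excess of prenal limits a second homologation.

Step 2
Reactants: 4 4-hydroxy-1-methylquinolin-2(1H)-one; 3 (2E)-5-methylhexa-2,4-dienal
Product: 6 (4S)-2-hydroxy-6-methyl-4-(2-methylprop-1-en-1-yl)-2,3,4,6-tetrahydro-5H-pyrano[3,2-c]quinolin-5-one (lactol as anomer mixture), via open-chain aldehyde 5 (not isolated)
Conditions: (S)-2-[diphenyl(trimethylsilyloxy)methyl]pyrrolidine (20 mol%), CH2Cl2, 0 °C to rt
Reagents that add atoms: none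
Why: Iminium-catalysed Michael addition/hemiacetalisation of a cyclic 1,3-dicarbonyl enol to an enal; C3 of 4 should attack the β-carbon of the dienyl iminium ion (the δ-carbon is blocked by its two methyl groups) on the face away from the diphenyl(silyloxy)methyl arm, setting the isobutenyl-bearing centre as (S), and ring C closes by hemiacetalisation.

Step 3
Reactants: 6 lactol
Product: 8 (4R)-6-methyl-4-(2-methylprop-1-en-1-yl)-4,6-dihydro-5H-pyrano[3,2-c]quinolin-5-one (glycal), via anomeric mesylate 7 (not isolated)
Conditions: MsCl, Et3N, CH2Cl2, 0 to 40 °C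
Reagents that add atoms: none
Why: One-pot mesylation–elimination of a lactol to the cyclic enol ether (glycal-type dehydration); the stereocentre is not touched, and its descriptor changes to (R) only because the CIP ranking changes.

Step 4
Reactants: 4 4-hydroxy-1-methylquinolin-2(1H)-one
Product: 9 4-hydroxy-3-iodo-1-methylquinolin-2(1H)-one
Conditions: NIS, MeCN, rt
Reagents that add atoms: N-iodosuccinimide, O=C1CCC(=O)N1I
Why: Electrophilic iodination of the enolic C3 position; the iodine blocks C-alkylation in step 5 and is the radical precursor for step 6.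

Step 5
Reactants: 9 4-hydroxy-3-iodo-1-methylquinolin-2(1H)-one; 10 methyl but-2-ynoate
Product: 11 methyl (2E)-3-[(3-iodo-1-methyl-2-oxo-1,2-dihydroquinolin-4-yl)oxy]but-2-enoate
Conditions: K2CO3 (0.3 equiv), DMF, 60 °C
Reagents that add atoms: none
Why: Base-mediated oxa-Michael addition of the quinolinolate to the ynoate; with C3 blocked only O-attack is possible, and the thermodynamically preferred (E)-β-aryloxycrotonate is expected (the alkene geometry is lost in step 6).

Step 6
Reactants: 8 glycal; 11 iodo-crotonate
Product: 12 methyl ester of the full ring system: the target with one methyl of the O–C(CH3)2 carbon replaced by CH2CO2Me; isobutenyl CH (R), O–CH (S), ring-fusion CH on unit 2 (S); rings C and D cis-fused, isobutenyl trans to ring D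
Conditions: 11 (2 equiv), Bu3SnH (2.2 equiv) and AIBN (0.3 equiv) by syringe pump over 10 h, PhH (0.3 M in 8), 80 °C, dark
Reagents that add atoms: none
Why: Proposed new method: Bu3Sn• abstracts iodine from 11, the electron-poor quinolon-3-yl σ-radical adds to the enol ether C=C of 8 at the carbon β to the ring oxygen, the resulting nucleophilic α-oxy radical of ring C closes ring D by 6-exo-trig attack on the β-carbon of the β-aryloxycrotonate (the carbon bearing the methyl group and the quinolone oxygen), and the α-ester radical takes hydrogen from Bu3SnH. The closest known reaction types are intermolecular addition of (hetero)aryl radicals to vinyl ethers and glycals, radical annulation by addition then cyclisation onto an ortho-tethered acceptor, and 6-exo cyclisation of α-alkoxy radicals onto β-alkoxyacrylates in cyclic ether synthesis; combining them on one substrate pair is new. The ring-fusion CH bonded to unit 2 is set by approach of the aryl radical anti to the neighbouring isobutenyl group of 8, and the O–CH centre is set by the short tether together with axial attack on the ring C α-oxy radical, which allow only the cis ring fusion. The step needs addition to the enol ether in preference to the isobutenyl alkene and to reduction by the hydride; this rests on the polarity match between the electron-poor σ-radical and the cyclic enol ether, on the excess of 11 and on a low stationary hydride concentration. 6-Exo rather than 7-endo closure is secured by the ester at the alkene terminus, which makes the oxygen-bearing carbon the electrophilic one.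

Step 7
Reactants: 12 methyl ester
Product: 13 the corresponding carboxylic acid (CH2CO2H on the quaternary carbon of ring D)
Conditions: Me3SnOH, ClCH2CH2Cl, 80 °C; then 0.1 M HCl wash
Reagents that add atoms: trimethyltin hydroxide, C[Sn](C)(C)O
Why: Near-neutral ester cleavage with Me3SnOH, chosen because hydroxide or alkoxide could trigger E1cB loss of the quinolinolate that sits β to the ester.

Step 8
Reactants: 13 carboxylic acid
Product: 15 target CNP0107253.2, via thiohydroxamate ester 14 (not isolated)
Conditions: N-hydroxypyridine-2-thione, DCC, DMAP (cat.), CH2Cl2, 0 °C, dark; then t-BuSH, AIBN (cat.), PhH, 80 °C, dark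
Reagents that add atoms: none
Why: Barton reductive decarboxylation: the thermal chain gives the primary radical, which the thiol should reduce faster than β-scission of the neighbouring C–O bond, turning the acetic acid arm into the second methyl group; the chain is run without light to avoid photochemistry of the quinolone chromophores.

**Compound list**

1 | 3-methylbut-2-enal | CC(C)=CC=O | starting material
2 | (triphenylphosphoranylidene)acetaldehyde | O=CC=P(c1ccccc1)(c1ccccc1)c1ccccc1 | starting material
3 | (2E)-5-methylhexa-2,4-dienal | CC(C)=C/C=C/C=O | intermediate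
4 | 4-hydroxy-1-methylquinolin-2(1H)-one | Cn1c(=O)cc(O)c2ccccc12 | starting material
5 | (3S)-3-(4-hydroxy-1-methyl-2-oxo-1,2-dihydroquinolin-3-yl)-5-methylhex-4-enal | CC(C)=C[C@H](CC=O)c1c(O)c2ccccc2n(C)c1=O | intermediate
6 | (4S)-2-hydroxy-6-methyl-4-(2-methylprop-1-en-1-yl)-2,3,4,6-tetrahydro-5H-pyrano[3,2-c]quinolin-5-one | CC(C)=C[C@H]1c2c(c3ccccc3n(C)c2=O)OC(O)C1 | intermediate
7 | anomeric methanesulfonate of 6 | CC(C)=C[C@H]1c2c(c3ccccc3n(C)c2=O)OC(OS(C)(=O)=O)C1 | intermediate
8 | (4R)-6-methyl-4-(2-methylprop-1-en-1-yl)-4,6-dihydro-5H-pyrano[3,2-c]quinolin-5-one | CC(C)=C[C@H]1c2c(c3ccccc3n(C)c2=O)OC=C1 | intermediate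
9 | 4-hydroxy-3-iodo-1-methylquinolin-2(1H)-one | Cn1c(=O)c(I)c(O)c2ccccc12 | intermediate
10 | methyl but-2-ynoate | CC#CC(=O)OC | starting material
11 | methyl (2E)-3-[(3-iodo-1-methyl-2-oxo-1,2-dihydroquinolin-4-yl)oxy]but-2-enoate | COC(=O)/C=C(\C)Oc1c(I)c(=O)n(C)c2ccccc12 | intermediate
12 | methyl ester: target with CH2CO2Me in place of one methyl on the ring D quaternary carbon | CC(C)=C[C@H]1c2c(c3ccccc3n(C)c2=O)O[C@H]2[C@@H]1c1c(c3ccccc3n(C)c1=O)OC2(C)CC(=O)OC | intermediate
13 | carboxylic acid corresponding to 12 | CC(C)=C[C@H]1c2c(c3ccccc3n(C)c2=O)O[C@H]2[C@@H]1c1c(c3ccccc3n(C)c1=O)OC2(C)CC(=O)O | intermediate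
14 | 2-thioxopyridin-1(2H)-yl ester of 13 | CC(C)=C[C@H]1c2c(c3ccccc3n(C)c2=O)O[C@H]2[C@@H]1c1c(c3ccccc3n(C)c1=O)OC2(C)CC(=O)On1ccccc1=S | intermediate
15 | CNP0107253.2: cis-fused bis(pyranoquinolinone), isobutenyl CH (R), O–CH (S), ring-fusion CH (S) | CC(C)=C[C@H]1c2c(c3ccccc3n(C)c2=O)O[C@H]2[C@@H]1c1c(c3ccccc3n(C)c1=O)OC2(C)C | target

**Step count**

Total steps: 8. Longest linear sequence: 6 (steps 1, 2, 3, 6, 7, 8).

**Steps most likely to fail**

Step 6. The aryl radical may be lost before it meets 8, either by reduction by the hydride or by 1,5-hydrogen transfer from the crotonate methyl group. It may also add to the isobutenyl alkene, or the ring C radical may be reduced before it cyclises. The fallback uses known reaction types, sets out from 8 and 4, and returns to the route at 12. Oxidative [3+2] cycloaddition of 4 to the enol ether of 8 with (NH4)2Ce(NO3)6 (NaHCO3, MeCN, 0 °C) should give the cis-fused furo-acetal F1. In F1, C3 of unit 2 sits on the ring-fusion carbon and its 4-oxygen on the acetal carbon, both anti to the isobutenyl group. PhSH with BF3·OEt2 (CH2Cl2, −40 °C) should open the five-membered acetal ring to the S-phenyl monothioacetal F2, which has a free 4-hydroxy group. K2CO3-mediated addition of F2 to 10 should give the β-aryloxycrotonate F3. Bu3SnH/AIBN (PhH, 80 °C, slow addition) then generates the same ring C α-oxy radical from the C–S bond and closes ring D by the same 6-exo cyclisation, giving 12.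

Step 2. The dienal may react by 1,2-addition followed by condensation and electrocyclisation to a 2H-pyran, or the facial selectivity may be poor. The fallback sets out from 4 and returns at 6. Condensation of 4 with ethyl propiolate (Pd(OAc)2 cat., CF3CO2H, rt) should give the pyranoquinolinedione F4. A Hayashi–Miyaura conjugate addition of 2-methylprop-1-en-1-ylboronic acid ([Rh(OH)(cod)]2 with a chiral bisphosphine such as SEGPHOS, dioxane/H2O, 50 °C; ligand enantiomer chosen for the (4S) product) should give the lactone F5. DIBAL-H (CH2Cl2, −78 °C) then reduces F5 to lactol 6.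

Step 5. O-addition of the hindered, weakly nucleophilic quinolinolate to a β-substituted ynoate may be too slow. The fallback sets out from 9 and returns at 11. Methyl acetoacetate is converted with TsCl (Et3N, N-methylimidazole, CH2Cl2) into the enol tosylate F6. Addition–elimination of the caesium salt of 9 on F6 (Cs2CO3, DMF, 60 °C) should give 11.

**Further compounds**

F1 | step 6 | cis-fused furo-acetal from 8 and 4 (unit 2 C3 on the ring-fusion CH, its 4-O on the acetal CH) | CC(C)=C[C@H]1c2c(c3ccccc3n(C)c2=O)O[C@H]2[C@@H]1c1c(c3ccccc3n(C)c1=O)O2
F2 | step 6 | ring C S-phenyl monothioacetal carrying the 4-hydroxyquinolone on the adjacent CH | CC(C)=C[C@H]1c2c(c3ccccc3n(C)c2=O)OC(Sc3ccccc3)[C@@H]1c1c(O)c2ccccc2n(C)c1=O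
F3 | step 6 | O-[(E)-4-methoxy-4-oxobut-2-en-2-yl] ether of F2 | CC(C)=C[C@H]1c2c(c3ccccc3n(C)c2=O)OC(Sc3ccccc3)[C@@H]1c1c(O/C(C)=C/C(=O)OC)c2ccccc2n(C)c1=O
F4 | step 2 | 6-methyl-2H-pyrano[3,2-c]quinoline-2,5(6H)-dione | Cn1c(=O)c2ccc(=O)oc2c2ccccc12
F5 | step 2 | (4S)-6-methyl-4-(2-methylprop-1-en-1-yl)-3,4-dihydro-2H-pyrano[3,2-c]quinoline-2,5(6H)-dione | CC(C)=C[C@H]1c2c(c3ccccc3n(C)c2=O)OC(=O)C1
F6 | step 5 | methyl (2E)-3-{[(4-methylphenyl)sulfonyl]oxy}but-2-enoate | COC(=O)/C=C(\C)OS(=O)(=O)c1ccc(C)cc1
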